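**Retrosynthetic overview**

1. Numbering: C1 ketone carbon; C2=C3 enone alkene (CH3 on C3); C4 and C11 cyclobutane CH on C3 and C1; C5 cyclobutane CH on C6 (CMe2); C7 O-senecioyl carbinol; C8 CH2; C9 O-tigloyl carbinol; C10 methyl-bearing quaternary cyclobutane carbon. The plan rests on the cyclobutane C4–C5–C11–C10: C4 and C11 are both β to the methyl carbon on C10, and each carries its outside carbon (C3, C1) on the methyl face, opposite the C6–C9 bridge of the seven-membered ring.
2. Target ⇒ tigloylation of C9–OH ⇒ Evans–Tishchenko reaction of the C7-hydroxy C9-ketone (senecioate and C9 carbinol) ⇒ catalyst-controlled conjugate borylation/oxidation of the C7=C8 enone.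
3. Cyclohexenone ring (C1, C2, C3, C4, C10, C11) ⇒ enantioselective amine-catalysed aldol condensation (C2–C3) of the meso C4,C11-diacetyl compound ⇒ ozonolysis of two isopropenyl groups, after the carboxamide carbon on C10 has been reduced to CH3 (the aminoquinoline would not survive ozone).
4. C3–C4 and C1–C11 ⇒ twofold 8-aminoquinoline-directed palladium C–H alkenylation of the bicyclo[4.1.1]octane-1-carboxamide (C9 dioxolane) with 2-iodopropene.
5. Bicycle ⇒ sulfonyl-carbanion acylation (C8–C9) onto the ester cis to the side chain of a cyclobutane-1,1-diester ⇒ malonate/1,3-ditosylate cyclobutanation. Ring order: cyclobutane, seven-membered ring, cyclohexenone.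

Key step: step 12

Assumption: the sense of induction of the chiral bisphosphine (step 21) is inferred by analogy; the antipodal catalyst is used instead if a model correlation shows the reverse sense. The pseudo-enantiomer of the chiral amine used in step 18 is chosen by a model correlation.

**Route**

Step 1
Reactants: 1 diethyl isopropylidenemalonate; 2 vinylmagnesium bromide
Product: 3 diethyl 2-(2-methylbut-3-en-2-yl)malonate
Conditions: CuI (10 mol%), THF, −30 → 0 °C; aq. NH4Cl
Reagents that add atoms: none
Why: Copper-catalysed conjugate addition of the vinyl Grignard reagent to the doubly activated alkylidene malonate builds quaternary C6 with its two methyl groups; no stereocentre is formed.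

Step 2
Reactants: 3 diethyl 2-(2-methylbut-3-en-2-yl)malonate
Product: 4 2-(2-methylbut-3-en-2-yl)propane-1,3-diol
Conditions: LiAlH4, THF, 0 °C → reflux; aqueous NaOH work-up
Reagents that add atoms: none
Why: LiAlH4 reduction of both ester groups gives the 1,3-diol whose CH2OH carbons become C4 and C11; the isolated vinyl group is inert.

Step 3
Reactants: 4 2-(2-methylbut-3-en-2-yl)propane-1,3-diol
Product: 5 2-(2-methylbut-3-en-2-yl)propane-1,3-diyl bis(4-methylbenzenesulfonate)
Conditions: TsCl (2.5 equiv), pyridine, 0 °C → rt
Reagents that add atoms: 4-toluenesulfonyl chloride, Cc1ccc(cc1)S(Cl)(=O)=O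
Why: Sulfonylation of the two primary alcohols makes C4 and C11 electrophilic for the ring closure.

Step 4
Reactants: 5 2-(2-methylbut-3-en-2-yl)propane-1,3-diyl bis(4-methylbenzenesulfonate); 6 diethyl malonate
Product: 7 diethyl 3-(2-methylbut-3-en-2-yl)cyclobutane-1,1-dicarboxylate
Conditions: NaH (2.2 equiv), dioxane, reflux
Reagents that add atoms: none
Why: Twofold SN2 alkylation of sodiomalonate (malonic ester cyclobutane synthesis) closes the ring C10–C4–C5–C11, the second 4-exo-tet alkylation being helped by the bulky group on C5; the two esters on C10 are identical, so no stereocentre arises.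

Step 5
Reactants: 7 diethyl 3-(2-methylbut-3-en-2-yl)cyclobutane-1,1-dicarboxylate
Product: 8 diethyl 3-[2-methyl-4-(phenylsulfanyl)butan-2-yl]cyclobutane-1,1-dicarboxylate
Conditions: PhSH (1.5 equiv), AIBN (cat.), toluene, 80 °C
Reagents that add atoms: thiophenol, Sc1ccccc1
Why: Radical-chain thiol–ene addition puts sulfur on the terminal carbon (anti-Markovnikov), because the thiyl radical adds to the unsubstituted alkene end, giving C7H2–C8H2–SPh.

Step 6
Reactants: 8 diethyl 3-[2-methyl-4-(phenylsulfanyl)butan-2-yl]cyclobutane-1,1-dicarboxylate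
Product: 9 diethyl 3-[2-methyl-4-(phenylsulfonyl)butan-2-yl]cyclobutane-1,1-dicarboxylate
Conditions: mCPBA (2.2 equiv), CH2Cl2, 0 °C → rt
Reagents that add atoms: 3-chloroperbenzoic acid, OOC(=O)c1cccc(Cl)c1
Why: Peracid oxidation of the sulfide to the sulfone makes the C8 hydrogens acidic enough for carbanion formation; the esters are untouched.

Step 7
Reactants: 9 diethyl 3-[2-methyl-4-(phenylsulfonyl)butan-2-yl]cyclobutane-1,1-dicarboxylate
Product: 10 ethyl 5,5-dimethyl-2-oxo-3-(phenylsulfonyl)bicyclo[4.1.1]octane-1-carboxylate (racemic, sulfonyl-bearing C8 as an epimer mixture)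
Conditions: LiN(iPr)2 (2.2 equiv), THF (0.02 M), −78 → 0 °C; aq. NH4Cl
Reagents that add atoms: none
Why: Intramolecular Claisen-type acylation of the α-sulfonyl carbanion at C8 by a malonate ester closes the seven-membered ring (C8–C9 bond); the tether on C5 can reach only the ester on its own ring face, so the surviving ester sits on the opposite face, which fixes the C5/C10 relationship, and the second equivalent of base stores the product as its stabilised anion.

Step 8
Reactants: 10 ethyl 5,5-dimethyl-2-oxo-3-(phenylsulfonyl)bicyclo[4.1.1]octane-1-carboxylate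
Product: 11 ethyl 5,5-dimethyl-2-oxobicyclo[4.1.1]octane-1-carboxylate
Conditions: Al(Hg), THF/H2O 9:1, rt
Reagents that add atoms: none
Why: Single-electron reductive cleavage of the C–S bond of a β-keto sulfone (aluminium amalgam desulfonylation) gives the C9 ketone with C8 as CH2 and removes the only stereocentre of 10.

Step 9
Reactants: 11 ethyl 5,5-dimethyl-2-oxobicyclo[4.1.1]octane-1-carboxylate
Product: 12 ethyl 5,5-dimethylspiro[bicyclo[4.1.1]octane-2,2'-[1,3]dioxolane]-1-carboxylate
Conditions: (Me3SiOCH2)2, Me3SiOTf (cat.), CH2Cl2, −20 °C → rt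
Reagents that add atoms: 1,2-bis(trimethylsilyloxy)ethane, C[Si](C)(C)OCCO[Si](C)(C)C
Why: Silyl-triflate-catalysed ketalisation with the bis-silyl ether of glycol works at low temperature on hindered ketones and masks C9, so that neither the carbonyl nor the C8 hydrogens interfere later.

Step 10
Reactants: 12 ethyl 5,5-dimethylspiro[bicyclo[4.1.1]octane-2,2'-[1,3]dioxolane]-1-carboxylate
Product: 13 5,5-dimethylspiro[bicyclo[4.1.1]octane-2,2'-[1,3]dioxolane]-1-carboxylic acid
Conditions: KOH, EtOH/H2O, 80 °C; then 1 M HCl to pH 4, 0 °C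
Reagents that add atoms: potassium hydroxide, [K+].[OH-]
Why: Saponification of the hindered bridgehead ester is safe once C9 is a ketal (no retro-Claisen cleavage of a β-keto ester), and cold acidification to pH 4 spares the dioxolane.

Step 11
Reactants: 13 5,5-dimethylspiro[bicyclo[4.1.1]octane-2,2'-[1,3]dioxolane]-1-carboxylic acid; 14 8-aminoquinoline
Product: 16 N-(quinolin-8-yl)-5,5-dimethylspiro[bicyclo[4.1.1]octane-2,2'-[1,3]dioxolane]-1-carboxamide, via acid chloride 15 (not isolated)
Conditions: 1-chloro-N,N,2-trimethylprop-1-en-1-amine, CH2Cl2, rt; then 14, Et3N, DMAP (cat.), CH2Cl2, rt → 40 °C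
Reagents that add atoms: none
Why: The neutral chloro-enamine converts the hindered acid into its chloride without HCl (the ketal survives), and N-acylation of 8-aminoquinoline installs the bidentate directing group on C10.

Step 12
Reactants: 16 N-(quinolin-8-yl)-5,5-dimethylspiro[bicyclo[4.1.1]octane-2,2'-[1,3]dioxolane]-1-carboxamide; 17 2-iodopropene
Product: 19 meso N-(quinolin-8-yl)-5,5-dimethyl-7,8-di(prop-1-en-2-yl)spiro[bicyclo[4.1.1]octane-2,2'-[1,3]dioxolane]-1-carboxamide (isopropenyl groups on C4 and C11 both cis to the carboxamide), via mono-isopropenyl amide 18 (not isolated)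
Conditions: Pd(OAc)2 (15 mol%), AgOAc (3 equiv), 17 (6 equiv), (BnO)2PO2H (20 mol%), t-AmOH, 90 °C, sealed tube
Reagents that add atoms: none
Why: Chelation of Pd(OAc)2 by the amide nitrogen and the quinoline nitrogen brings the metal next to the C4–H bond that is cis to the carbonyl group; acetate-assisted C–H cleavage (concerted metalation–deprotonation) gives a five-membered palladacycle of divalent palladium, which adds 2-iodopropene oxidatively (tetravalent palladium) and forms C3–C4 by reductive elimination while AgOAc takes up iodide, and mono-adduct 18 runs through the same cycle at C11 to form C1–C11. The closest known reaction type is the 8-aminoquinoline-directed palladium-catalysed β-C(sp3)–H arylation and alkenylation of cyclobutanecarboxamides, including twofold reaction of 1-substituted cyclobutanes. No ring is closed in this step. The new stereocentres C4 and C11 are set by the palladacycle, which can form only on the ring face that carries the amide, so both alkenyl groups enter cis to the carboxamide and trans to the C6–C9 bridge. The step needs this cis selectivity and complete double reaction: C10 carries no hydrogen and cannot epimerise, its full substitution presses the directing group toward the ring, the only β-C–H bonds are those of the two equivalent cyclobutane CH2 groups (C9 is a ketal carbon), and excess iodide drives the second coupling. Enantiocontrol is not required, because 19 has a mirror plane through C5, C10 and the C6–C9 bridge.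

Step 13
Reactants: 19 meso bis(isopropenyl) amide
Product: 20 tert-butyl N-acyl-N-(quinolin-8-yl)carbamate of 19 (N-Boc derivative, meso)
Conditions: Boc2O (5 equiv), DMAP, MeCN, 70 °C
Reagents that add atoms: di-tert-butyl dicarbonate, CC(C)(C)OC(=O)OC(=O)OC(C)(C)C
Why: DMAP-catalysed N-acylation turns the secondary amide into a twisted N-acyl carbamate with an electrophilic acyl carbon; the aminoquinoline must leave before ozone is used, since ozone would also cleave the electron-rich amidoquinoline ring.

Step 14
Reactants: 20 N-Boc derivative of 19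
Product: 21 [5,5-dimethyl-7,8-di(prop-1-en-2-yl)spiro[bicyclo[4.1.1]octane-2,2'-[1,3]dioxolan]-1-yl]methanol (meso)
Conditions: LiAlH4, THF, 0 °C
Reagents that add atoms: none
Why: Reductive cleavage of an N-acyl carbamate: hydride attacks the ketone-like acyl carbonyl rather than the tert-butyl-shielded carbamate carbonyl, the tetrahedral intermediate expels the carbamate anion, and the aldehyde so formed is reduced on to the neopentyl alcohol.

Step 15
Reactants: 21 neopentyl alcohol
Product: 22 5,5-dimethyl-7,8-di(prop-1-en-2-yl)spiro[bicyclo[4.1.1]octane-2,2'-[1,3]dioxolane]-1-carbaldehyde (meso)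
Conditions: Dess–Martin periodinane, NaHCO3, CH2Cl2, rt; crude product taken on at once
Reagents that add atoms: none
Why: Dess–Martin oxidation of the primary alcohol stops at the non-enolisable aldehyde; bicarbonate protects the ketal, and immediate use avoids an acid-promoted carbonyl-ene reaction with a neighbouring isopropenyl group.

Step 16
Reactants: 22 aldehyde
Product: 24 meso 1,5,5-trimethyl-7,8-di(prop-1-en-2-yl)spiro[bicyclo[4.1.1]octane-2,2'-[1,3]dioxolane], via hydrazone 23 (not isolated)
Conditions: N2H4·H2O, KOH, diethylene glycol, 130 → 200 °C, argon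
Reagents that add atoms: none
Why: Wolff–Kishner reduction (Huang–Minlon procedure) turns the aldehyde carbon into the C10 methyl group through the hydrazone anion and loss of N2; ketal and unconjugated alkenes tolerate hot KOH, and the ionic pathway avoids the ring opening open to a cyclobutylcarbinyl radical.

Step 17
Reactants: 24 meso bis(isopropenyl) ketal
Product: 26 meso 7,8-diacetyl-1,5,5-trimethylspiro[bicyclo[4.1.1]octane-2,2'-[1,3]dioxolane] (acetyl groups on C4 and C11 cis to the C10 methyl), via bis-ozonide 25 (not isolated)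
Conditions: O3, CH2Cl2, −78 °C (Sudan Red 7B end point); then Me2S, −78 °C → rt
Reagents that add atoms: ozone, [O-][O+]=O
Why: Ozonolysis with reductive work-up cleaves both 1,1-disubstituted alkenes to methyl ketones; the ketal and the saturated framework are inert, and the acetyl groups stay on the less crowded ring face, cis to the C10 methyl.

Step 18
Reactants: 26 meso diketone
Product: 28 tricyclic enone ketal (C1 ketone, C2=C3 with CH3 on C3, C9 dioxolane; C4, C5, C10, C11 as in the target), via aldol adduct 27 (not isolated)
Conditions: 9-amino-9-deoxy-epi-quinidine or 9-amino-9-deoxy-epi-quinine (20 mol%, the pseudo-enantiomer that furnishes 28), AcOH (60 mol%), toluene, 4 Å MS, rt → 45 °C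
Reagents that add atoms: none
Why: Primary-amine (enamine) catalysed intramolecular aldol condensation of a 2,6-heptanedione unit: the enamine of one acetyl group attacks the other carbonyl (6-enolexo-exo-trig), the locked cyclobutane already holds both groups 1,3-cis, and dehydration gives the C1–C2=C3 enone; the chiral amine decides which of the two enantiotopic acetyl groups is the donor and so fixes the absolute configuration at C4, C5, C10 and C11.

Step 19
Reactants: 28 tricyclic enone ketal
Product: 29 tricyclic C1,C9-dione with the C2=C3 enone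
Conditions: 2 M HCl, THF, rt
Reagents that add atoms: water, O
Why: Acid-catalysed hydrolysis of the dioxolane frees the hindered C9 ketone; the enone and the cage tolerate dilute acid at room temperature.

Step 20
Reactants: 29 tricyclic dione
Product: 31 tricyclic C2,C7-diene-1,9-dione, via silyl enol ether 30 (not isolated)
Conditions: LiN(SiMe3)2, Me3SiCl, THF, −78 °C; then Pd(OAc)2 (1.1 equiv), MeCN, rt
Reagents that add atoms: none
Why: Saegusa–Ito dehydrogenation: kinetic α-deprotonation is possible only at C8 (C10 is quaternary and C11, the α' carbon of the enone, is a bridgehead), and Pd(OAc)2 converts the C8=C9 silyl enol ether into the C7=C8 enone by β-hydride elimination.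

Step 21
Reactants: 31 tricyclic dienedione
Product: 33 7-hydroxy C1,C9-dione (C7 oxygen on the side of C4), via C7 boronate 32 (not isolated)
Conditions: CuCl (5 mol%), NaOtBu (10 mol%), (R,R)-2,3-bis(tert-butylmethylphosphino)quinoxaline (6 mol%), B2pin2 (1.1 equiv), MeOH (2 equiv), THF, 0 °C; then 30% H2O2, pH 7 phosphate buffer, 0 °C
Reagents that add atoms: hydrogen peroxide, OO
Why: Copper-catalysed enantioselective conjugate borylation followed by stereoretentive C–B oxidation gives the β-hydroxy ketone; the β-monosubstituted C7=C8 enone reacts ahead of the β,β-disubstituted C2=C3 enone, and because the two faces of C7 differ only through remote groups, the chiral bisphosphine sets the C7 configuration.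

Step 22
Reactants: 33 7-hydroxy dione; 34 3-methylbut-2-enal
Product: 35 9-hydroxy 7-(3-methylbut-2-enoate) (C9 hydroxyl on the side of C11, anti to the C7 ester)
Conditions: SmI2 (30 mol%), 34 (6 equiv), THF, −10 °C
Reagents that add atoms: none
Why: Evans–Tishchenko reaction: the samarium-bound hemiacetal formed from the C7 hydroxyl and the aldehyde delivers hydride intramolecularly to C9 on the face of the C7 oxygen, so the new C9 hydroxyl is 1,3-anti to it, while C7 is acylated as the senecioate in the same step.

Step 23
Reactants: 35 9-hydroxy 7-senecioate; 36 tiglic acid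
Product: 37 target CNP0277258.1 (C9 tiglate, C7 senecioate)
Conditions: 36, 2,4,6-trichlorobenzoyl chloride, Et3N, THF, rt; then 35, DMAP, toluene, rt → 60 °C
Reagents that add atoms: none
Why: Yamaguchi esterification through the mixed anhydride acylates the hindered C9 hydroxyl without the amine-induced ketene formation that deconjugates tigloyl chloride; the trans-1,3 arrangement of the two oxygens disfavours migration of the senecioate.

**Compound list**

1 | diethyl isopropylidenemalonate | CCOC(=O)C(=C(C)C)C(=O)OCC | starting material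
2 | vinylmagnesium bromide | C=C[Mg]Br | starting material
3 | diethyl 2-(2-methylbut-3-en-2-yl)malonate | CCOC(=O)C(C(=O)OCC)C(C)(C)C=C | intermediate
4 | 2-(2-methylbut-3-en-2-yl)propane-1,3-diol | OCC(CO)C(C)(C)C=C | intermediate
5 | 2-(2-methylbut-3-en-2-yl)propane-1,3-diyl bis(4-methylbenzenesulfonate) | Cc1ccc(cc1)S(=O)(=O)OCC(COS(=O)(=O)c1ccc(C)cc1)C(C)(C)C=C | intermediate
6 | diethyl malonate | CCOC(=O)CC(=O)OCC | starting material
7 | diethyl 3-(2-methylbut-3-en-2-yl)cyclobutane-1,1-dicarboxylate | CCOC(=O)C1(CC(C1)C(C)(C)C=C)C(=O)OCC | intermediate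
8 | diethyl 3-[2-methyl-4-(phenylsulfanyl)butan-2-yl]cyclobutane-1,1-dicarboxylate | CCOC(=O)C1(CC(C1)C(C)(C)CCSc1ccccc1)C(=O)OCC | intermediate
9 | diethyl 3-[2-methyl-4-(phenylsulfonyl)butan-2-yl]cyclobutane-1,1-dicarboxylate | CCOC(=O)C1(CC(C1)C(C)(C)CCS(=O)(=O)c1ccccc1)C(=O)OCC | intermediate
10 | ethyl 5,5-dimethyl-2-oxo-3-(phenylsulfonyl)bicyclo[4.1.1]octane-1-carboxylate (racemic, C8 epimers) | CCOC(=O)C12CC(C1)C(C)(C)CC(C2=O)S(=O)(=O)c1ccccc1 | intermediate
11 | ethyl 5,5-dimethyl-2-oxobicyclo[4.1.1]octane-1-carboxylate | CCOC(=O)C12CC(C1)C(C)(C)CCC2=O | intermediate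
12 | ethyl 5,5-dimethylspiro[bicyclo[4.1.1]octane-2,2'-[1,3]dioxolane]-1-carboxylate | CCOC(=O)C12CC(C1)C(C)(C)CCC23OCCO3 | intermediate
13 | 5,5-dimethylspiro[bicyclo[4.1.1]octane-2,2'-[1,3]dioxolane]-1-carboxylic acid | OC(=O)C12CC(C1)C(C)(C)CCC23OCCO3 | intermediate
14 | 8-aminoquinoline | Nc1cccc2cccnc12 | starting material
15 | 5,5-dimethylspiro[bicyclo[4.1.1]octane-2,2'-[1,3]dioxolane]-1-carbonyl chloride | ClC(=O)C12CC(C1)C(C)(C)CCC23OCCO3 | intermediate
16 | N-(quinolin-8-yl)-5,5-dimethylspiro[bicyclo[4.1.1]octane-2,2'-[1,3]dioxolane]-1-carboxamide | O=C(Nc1cccc2cccnc12)C34CC(C3)C(C)(C)CCC45OCCO5 | intermediate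
17 | 2-iodopropene | CC(I)=C | starting material
18 | mono-isopropenyl amide, isopropenyl cis to the carboxamide (racemic, one enantiomer drawn) | O=C(Nc1cccc2cccnc12)[C@@]34[C@@H](C(C)=C)[C@@H](C3)C(C)(C)CCC45OCCO5 | intermediate
19 | meso bis(isopropenyl) amide, both alkenyl groups cis to the carboxamide | O=C(Nc1cccc2cccnc12)[C@@]34[C@@H](C(C)=C)[C@@H]([C@H]3C(C)=C)C(C)(C)CCC45OCCO5 | intermediate
20 | N-Boc derivative of 19 | CC(C)(C)OC(=O)N(c1cccc2cccnc12)C(=O)[C@@]34[C@@H](C(C)=C)[C@@H]([C@H]3C(C)=C)C(C)(C)CCC45OCCO5 | intermediate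
21 | meso C10 hydroxymethyl bis(isopropenyl) ketal | OC[C@@]34[C@@H](C(C)=C)[C@@H]([C@H]3C(C)=C)C(C)(C)CCC45OCCO5 | intermediate
22 | meso C10 carbaldehyde | O=C[C@@]34[C@@H](C(C)=C)[C@@H]([C@H]3C(C)=C)C(C)(C)CCC45OCCO5 | intermediate
23 | hydrazone of 22 | NN=C[C@@]34[C@@H](C(C)=C)[C@@H]([C@H]3C(C)=C)C(C)(C)CCC45OCCO5 | intermediate
24 | meso 1,5,5-trimethyl-7,8-di(prop-1-en-2-yl)spiro[bicyclo[4.1.1]octane-2,2'-[1,3]dioxolane] | C[C@@]34[C@@H](C(C)=C)[C@@H]([C@H]3C(C)=C)C(C)(C)CCC45OCCO5 | intermediate
25 | bis(3-methyl-1,2,4-trioxolan-3-yl) compound (ozonide carbons undefined) | C[C@@]34[C@@H](C5(C)OCOO5)[C@@H]([C@H]3C3(C)OCOO3)C(C)(C)CCC45OCCO5 | intermediate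
26 | meso 7,8-diacetyl-1,5,5-trimethylspiro[bicyclo[4.1.1]octane-2,2'-[1,3]dioxolane] | C[C@@]34[C@@H](C(C)=O)[C@@H]([C@H]3C(C)=O)C(C)(C)CCC45OCCO5 | intermediate
27 | tricyclic aldol adduct (C3 tertiary alcohol, C3 configuration undefined) | O1CCOC12CCC(C)(C)[C@@H]3[C@H]4C(=O)CC(C)(O)[C@@H]3[C@]42C | intermediate
28 | tricyclic enone, C9 ethylene ketal | O1CCOC12CCC(C)(C)[C@@H]3[C@H]4C(=O)C=C(C)[C@@H]3[C@]42C | intermediate
29 | tricyclic C1,C9-dione, C2=C3 | O=C1CCC(C)(C)[C@@H]2[C@H]3C(=O)C=C(C)[C@@H]2[C@]31C | intermediate
30 | C9 trimethylsilyl enol ether (C8=C9) | C[Si](C)(C)OC1=CCC(C)(C)[C@@H]2[C@H]3C(=O)C=C(C)[C@@H]2[C@]31C | intermediate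
31 | tricyclic C2,C7-diene-1,9-dione | O=C1C=CC(C)(C)[C@@H]2[C@H]3C(=O)C=C(C)[C@@H]2[C@]31C | intermediate
32 | C7 pinacolboronate of the C1,C9-dione | O=C1C[C@@H](B2OC(C)(C)C(C)(C)O2)C(C)(C)[C@@H]3[C@H]4C(=O)C=C(C)[C@@H]3[C@]41C | intermediate
33 | 7-hydroxy C1,C9-dione | O=C1C[C@@H](O)C(C)(C)[C@@H]2[C@H]3C(=O)C=C(C)[C@@H]2[C@]31C | intermediate
34 | 3-methylbut-2-enal | CC(C)=CC=O | starting material
35 | 9-hydroxy 7-(3-methylbut-2-enoate) | O[C@@H]1C[C@@H](OC(=O)C=C(C)C)C(C)(C)[C@@H]2[C@H]3C(=O)C=C(C)[C@@H]2[C@]31C | intermediate
36 | tiglic acid, (E)-2-methylbut-2-enoic acid | C/C=C(\C)C(=O)O | starting material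
37 | CNP0277258.1 | C/C=C(\C)C(=O)O[C@@H]1C[C@@H](OC(=O)C=C(C)C)C(C)(C)[C@@H]2[C@H]3C(=O)C=C(C)[C@@H]2[C@]31C | target

**Step count and risks**

Total: 23 steps. Longest linear sequence: 23 steps, from 1.

Steps most likely to fail:

1. Step 12. The second alkenylation may stall, because the isopropenyl group already on C4 sits 1,3-cis to the C11–H bond and crowds the second palladation; the volatile iodide may also be consumed by homocoupling. Fallback, setting out from 16: twofold directed C–H alkynylation with (bromoethynyl)triisopropylsilane (Pd(OAc)2, AgOAc, LiCl, toluene, 110 °C) should give the bis[(triisopropylsilyl)ethynyl] amide F1, whose rod-shaped groups hardly interact at the ring. Bu4NF in THF then gives the bis(ethynyl) amide F2. Cp2ZrCl2-catalysed methylalumination with excess AlMe3 (CH2Cl2, rt) followed by protonolysis places CH3 on the inner alkyne carbon and turns each ethynyl into an isopropenyl group, which returns the route to 19.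

2. Step 18. The ring closure to the strained bicyclo[3.1.1]heptenone may be slow or reversible, or the catalyst may discriminate poorly between the two enantiotopic acetyl groups. Fallback, setting out from 26: aldol condensation without chiral control (pyrrolidine/AcOH in toluene, or KOH in MeOH) should give the racemate, that is 28 together with the mirror image of 28 F4, formed through 27 and the mirror image of 27 F3. The enantiomers are separated by preparative chromatography on a chiral stationary phase, and the route is re-entered at 28.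

3. Step 21. Facial selectivity at C7 may be poor, since only the catalyst distinguishes the two faces, or the C2=C3 enone may be borylated in competition. Fallback, setting out from 31: nucleophilic epoxidation with H2O2 under iminium catalysis by the trifluoroacetate salt of a cinchona-derived primary amine should give the C7–C8 epoxy ketone F5 (oxygen on the side of C4), which is separated from its diastereomer. Reductive opening at C8 with sodium phenylselenide ((PhSe)2, NaBH4, AcOH, EtOH) returns the route to 33.

**Further compounds**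

F1 | step 12 | meso N-(quinolin-8-yl)-5,5-dimethyl-7,8-bis[(triisopropylsilyl)ethynyl]spiro[bicyclo[4.1.1]octane-2,2'-[1,3]dioxolane]-1-carboxamide | O=C(Nc1cccc2cccnc12)[C@@]34[C@@H](C#C[Si](C(C)C)(C(C)C)C(C)C)[C@@H]([C@H]3C#C[Si](C(C)C)(C(C)C)C(C)C)C(C)(C)CCC45OCCO5
F2 | step 12 | meso N-(quinolin-8-yl)-7,8-diethynyl-5,5-dimethylspiro[bicyclo[4.1.1]octane-2,2'-[1,3]dioxolane]-1-carboxamide | O=C(Nc1cccc2cccnc12)[C@@]34[C@@H](C#C)[C@@H]([C@H]3C#C)C(C)(C)CCC45OCCO5
F3 | step 18 | mirror image of aldol adduct 27 | O1CCOC12CCC(C)(C)[C@H]3[C@@H]4C(=O)CC(C)(O)[C@H]3[C@@]42C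
F4 | step 18 | mirror image of tricyclic enone ketal 28 | O1CCOC12CCC(C)(C)[C@H]3[C@@H]4C(=O)C=C(C)[C@H]3[C@@]42C
F5 | step 21 | C7–C8 epoxide of 31, epoxide oxygen on the side of C4 | O=C1[C@H]2O[C@H]2C(C)(C)[C@@H]3[C@H]4C(=O)C=C(C)[C@@H]3[C@]41C
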